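## Retrosynthetic overview

1. Target 22 ⇐ ketone 20 by methylenation and desilylation. Ring C (the methylcyclohexene) is bought as (R)-carvone; rings A and B are closed last, together.
2. 20 ⇐ 18: anodic oxidation of a silyl enol ether/allylsilane gives a 2-silyloxyallyl cation that adds across a butadiene tethered through its 2-position (type 2 intramolecular (4+3)). This forms both seven-membered rings, the CH2 bridge and the bridgehead alkene.
3. 18 ⇐ 12 + 14: dienyl-ethyl arm by Negishi coupling at an enol triflate; cation precursor from a Weinreb amide arm.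
4. 12 ⇐ 5 + 10: side chain by hydroboration of the isopropenyl group (sets the CH–CH3 centre), methylenation and B-alkyl Suzuki coupling with an (E)-iodoalkenol.
5. 5 ⇐ 1 + 2: trans α'-alkylation of carvone, then reductive enol triflation.

Assumption: compounds 2, 10 and 13 are taken as catalogue compounds.

## Route

Step 1
Reactants: 1 (R)-(−)-carvone; 2 2-bromo-N-methoxy-N-methylacetamide
Product: 3 N-methoxy-N-methyl-2-[(1S,6R)-3-methyl-2-oxo-6-(prop-1-en-2-yl)cyclohex-3-en-1-yl]acetamide
Conditions: LiN(i-Pr)2, THF, −78 °C; then 2, DMPU, −78 → −30 °C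
Reagents that add atoms: none
Why: Kinetic α'-enolate alkylation of carvone, in which the electrophile enters anti to the isopropenyl group of the half-chair enolate, so the bought stereocentre sets the new ring centre trans (about 8:1 expected).

Step 2
Reactants: 3 N-methoxy-N-methyl-2-[(1S,6R)-3-methyl-2-oxo-6-(prop-1-en-2-yl)cyclohex-3-en-1-yl]acetamide
Product: 5 (5R,6S)-6-[2-(methoxy(methyl)amino)-2-oxoethyl]-2-methyl-5-(prop-1-en-2-yl)cyclohex-1-en-1-yl trifluoromethanesulfonate, via lithium enolate 4 (not isolated)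
Conditions: LiBH(s-Bu)3, THF, −78 °C; then Comins' reagent, −78 → 0 °C
Reagents that add atoms: Comins' reagent, N-(5-chloropyridin-2-yl)-N-(trifluoromethylsulfonyl)trifluoromethanesulfonamide, FC(F)(F)S(=O)(=O)N(c1ccc(Cl)cn1)S(=O)(=O)C(F)(F)F; LiBH(s-Bu)3, [Li+].CCC(C)[BH-](C(C)CC)C(C)CC (hydride to the product, lithium only in 4)
Why: Conjugate hydride reduction of the enone gives the regiodefined tetrasubstituted enolate, which is trapped on oxygen (reductive enolate triflation), while the Weinreb amide is inert to the bulky borohydride at −78 °C and no stereocentre is touched.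

Step 3
Reactants: 5 (5R,6S)-6-[2-(methoxy(methyl)amino)-2-oxoethyl]-2-methyl-5-(prop-1-en-2-yl)cyclohex-1-en-1-yl trifluoromethanesulfonate
Product: 7 (5S,6S)-5-[(2R)-1-hydroxypropan-2-yl]-6-[2-(methoxy(methyl)amino)-2-oxoethyl]-2-methylcyclohex-1-en-1-yl trifluoromethanesulfonate, via B-alkyl-9-BBN adduct 6 (not isolated)
Conditions: 9-BBN, THF, 0 °C → rt; then 30% H2O2, aq. NaOAc, 0 °C → rt
Reagents that add atoms: hydrogen peroxide, OO; 9-BBN, B1C2CCCC1CCC2 (its atoms stay only in 6)
Why: Anti-Markovnikov hydroboration–oxidation in which the bulky borane attacks the isopropenyl face opposite the substituted ring carbon, with the ring C–H eclipsing the C=CH2 bond (minimised allylic strain), the sense I recall for the isopropenyl group of amorpha-4,11-diene (dihydroartemisinic-type centre), so the two ring centres set the CH–CH3 centre (about 6:1 expected, minor epimer removed by chromatography) and the tetrasubstituted enol triflate is untouched.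

Step 4
Reactants: 7 (5S,6S)-5-[(2R)-1-hydroxypropan-2-yl]-6-[2-(methoxy(methyl)amino)-2-oxoethyl]-2-methylcyclohex-1-en-1-yl trifluoromethanesulfonate
Product: 9 (5S,6S)-5-[(2S)-but-3-en-2-yl]-6-[2-(methoxy(methyl)amino)-2-oxoethyl]-2-methylcyclohex-1-en-1-yl trifluoromethanesulfonate, via aldehyde 8 (not isolated)
Conditions: (COCl)2, DMSO, CH2Cl2, −78 °C; Et3N; then Ph3P=CH2 (from Ph3PCH3Br and KN(SiMe3)2, 4 equiv), THF, −78 → 0 °C
Reagents that add atoms: methylenetriphenylphosphorane, C=P(c1ccccc1)(c1ccccc1)c1ccccc1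
Why: Swern oxidation followed by Wittig methylenation in the same flask, so the epimerisable α-branched aldehyde is consumed cold by the non-stabilised ylide and the CH–CH3 centre is kept.

Step 5
Reactants: 9 (5S,6S)-5-[(2S)-but-3-en-2-yl]-6-[2-(methoxy(methyl)amino)-2-oxoethyl]-2-methylcyclohex-1-en-1-yl trifluoromethanesulfonate; 10 (E)-3-iodo-2-methylprop-2-en-1-ol
Product: 12 (5S,6S)-5-[(2S,5E)-7-hydroxy-6-methylhept-5-en-2-yl]-6-[2-(methoxy(methyl)amino)-2-oxoethyl]-2-methylcyclohex-1-en-1-yl trifluoromethanesulfonate, via B-alkyl-9-BBN adduct 11 (not isolated)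
Conditions: 9-BBN, THF, 0 °C → rt; then 10, Pd(dppf)Cl2 (5 mol %), AsPh3, Cs2CO3, DMF–H2O, rt
Reagents that add atoms: 9-BBN, B1C2CCCC1CCC2 (its atoms stay only in 11)
Why: B-alkyl Suzuki–Miyaura coupling in which 9-BBN adds only to the monosubstituted alkene and palladium inserts into the unhindered alkenyl iodide far faster than into the flanked tetrasubstituted enol triflate at room temperature, with the E geometry of 10 carried over.

Step 6
Reactants: 13 4-bromobut-1-yne
Product: 14 2-(2-bromoethyl)buta-1,3-diene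
Conditions: ethylene (1 atm), second-generation Grubbs catalyst RuCl2(=CHPh)(PCy3)(H2IMes) (3 mol %), CH2Cl2, rt
Reagents that add atoms: ethylene, C=C
Why: Ethylene–alkyne cross enyne metathesis turns the terminal alkyne into a 2-substituted buta-1,3-diene and tolerates the primary bromide.

Step 7
Reactants: 12 (5S,6S)-5-[(2S,5E)-7-hydroxy-6-methylhept-5-en-2-yl]-6-[2-(methoxy(methyl)amino)-2-oxoethyl]-2-methylcyclohex-1-en-1-yl trifluoromethanesulfonate; 14 2-(2-bromoethyl)buta-1,3-diene
Product: 16 2-[(1S,6S)-6-[(2S,5E)-7-hydroxy-6-methylhept-5-en-2-yl]-3-methyl-2-(3-methylidenepent-4-en-1-yl)cyclohex-2-en-1-yl]-N-methoxy-N-methylacetamide, via alkylzinc bromide 15 (not isolated)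
Conditions: 14, Zn, LiCl, THF, 45 °C; then 12, Pd(OAc)2 (5 mol %), SPhos (10 mol %), THF, rt → 45 °C (3 equiv of 15)
Reagents that add atoms: zinc, [Zn] (stays only in 15)
Why: Negishi coupling of a primary alkylzinc with the hindered enol triflate, which with the SPhos catalyst is faster than protonation of the zinc reagent by the free hydroxyl and leaves amide and diene untouched.

Step 8
Reactants: 16 2-[(1S,6S)-6-[(2S,5E)-7-hydroxy-6-methylhept-5-en-2-yl]-3-methyl-2-(3-methylidenepent-4-en-1-yl)cyclohex-2-en-1-yl]-N-methoxy-N-methylacetamide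
Product: 17 1-[(1S,6S)-6-[(2S,5E)-7-hydroxy-6-methylhept-5-en-2-yl]-3-methyl-2-(3-methylidenepent-4-en-1-yl)cyclohex-2-en-1-yl]-3-(trimethylsilyl)propan-2-one
Conditions: Me3SiCH2Li (2.5 equiv), THF, −78 → 0 °C; pH 7 buffer
Reagents that add atoms: (trimethylsilyl)methyllithium, [Li]C[Si](C)(C)C
Why: Weinreb ketone synthesis, where the chelated tetrahedral adduct prevents over-addition (one equivalent is spent on the hydroxyl) and buffered work-up keeps the β-ketosilane intact.

Step 9
Reactants: 17 1-[(1S,6S)-6-[(2S,5E)-7-hydroxy-6-methylhept-5-en-2-yl]-3-methyl-2-(3-methylidenepent-4-en-1-yl)cyclohex-2-en-1-yl]-3-(trimethylsilyl)propan-2-one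
Product: 18 (Z)-silyl enol ether/allylsilane: triisopropyl{[(1Z)-1-[(1R,6S)-3-methyl-2-(3-methylidenepent-4-en-1-yl)-6-[(2S,5E)-6-methyl-7-(triisopropylsilyloxy)hept-5-en-2-yl]cyclohex-2-en-1-yl]-3-(trimethylsilyl)prop-1-en-2-yl]oxy}silane
Conditions: LiN(i-Pr)2 (2.3 equiv), THF–DMPU, −78 °C; i-Pr3SiOTf (2.4 equiv), −78 → 0 °C; Et3N-buffered work-up
Reagents that add atoms: triisopropylsilyl trifluoromethanesulfonate, CC(C)[Si](C(C)C)(C(C)C)OS(=O)(=O)C(F)(F)F
Why: Kinetic enolisation and O-silylation, in which the C–Si bond of a β-ketosilane lies parallel to the carbonyl π system so the CH2Si protons are kinetically non-acidic and the base removes a ring-side CH2 proton, DMPU gives the (Z)-enolate, and the alkoxide is silylated in the same operation.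

Step 10
Reactants: 18 (Z)-silyl enol ether/allylsilane
Product: 20 (1S,2R,3S)-6-methyl-3-[(2S,5E)-6-methyl-7-(triisopropylsilyloxy)hept-5-en-2-yl]tricyclo[8.4.1.0^2,7]pentadeca-6,10-dien-14-one, via 2-silyloxyallyl cation 19 (not isolated)
Conditions: undivided cell, reticulated vitreous carbon anode, Pt cathode, constant current (0.5 mA cm−2, 2.2 F mol−1), Et4NOTs (0.1 M), 2,6-lutidine, CH2Cl2–(CF3)2CHOH 4:1, 5 mM, −20 °C
Reagents that add atoms: none
Why: Proposed new method: anodic desilylative generation of a 2-silyloxyallyl cation and its type 2 intramolecular (4+3) cycloaddition. The 2-silyloxyallylsilane is the most easily oxidised π system in 18 (an enol ether raised further by the allylic C–Si bond, estimated at least 0.5 V below the tetrasubstituted alkene and the diene); one-electron oxidation and loss of Me3Si+ give a 2-silyloxyallyl radical that is oxidised at once to cation 19; its ring-bound terminus bonds to C1 of the butadiene (which is tethered at C2) and its CH2 terminus to C4, closing rings B and A with the bridgehead alkene, and loss of i-Pr3Si+ from the oxocarbenium ion gives the ketone. The new bridgehead centre is set by A(1,3) strain in the Z cation, which holds the ring C–H in the plane next to OSi and the diene tether on one face, so the bridgehead hydrogen ends trans to the neighbouring ring hydrogen as in the target. The closest known reactions are (4+3) cycloadditions of 2-silyloxyallyl cations made by ionising 2-silyloxyallyl halides, anodic olefin couplings that use allylsilanes as electroauxiliaries, and type 2 intramolecular Diels–Alder and (5+2) cycloadditions.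

Step 11
Reactants: 20 (1S,2R,3S)-6-methyl-3-[(2S,5E)-6-methyl-7-(triisopropylsilyloxy)hept-5-en-2-yl]tricyclo[8.4.1.0^2,7]pentadeca-6,10-dien-14-one
Product: 22 (2E,6S)-2-methyl-6-[(1S,2R,3S)-6-methyl-14-methylidenetricyclo[8.4.1.0^2,7]pentadeca-6,10-dien-3-yl]hept-2-en-1-ol, via triisopropylsilyl ether 21 (not isolated)
Conditions: Ph3PCH3Br, KOt-Bu, toluene, 70 °C; then Bu4NF, THF, rt
Reagents that add atoms: methylenetriphenylphosphorane, C=P(c1ccccc1)(c1ccccc1)c1ccccc1
Why: Wittig methylenation of the cycloheptanone (its only stereogenic α-carbon is a bridgehead that cannot epimerise) followed by fluoride cleavage of the silyl ether in the same flask gives the target.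

## Compound list

1 | (R)-(−)-carvone, (5R)-2-methyl-5-(prop-1-en-2-yl)cyclohex-2-en-1-one | CC1=CC[C@H](CC1=O)C(C)=C | starting material
2 | 2-bromo-N-methoxy-N-methylacetamide | BrCC(=O)N(C)OC | starting material
3 | N-methoxy-N-methyl-2-[(1S,6R)-3-methyl-2-oxo-6-(prop-1-en-2-yl)cyclohex-3-en-1-yl]acetamide (trans) | CC1=CC[C@@H](C(C)=C)[C@H](CC(=O)N(C)OC)C1=O | intermediate
4 | lithium (5R,6S)-6-[2-(methoxy(methyl)amino)-2-oxoethyl]-2-methyl-5-(prop-1-en-2-yl)cyclohex-1-en-1-olate | CC1=C([O-])[C@@H](CC(=O)N(C)OC)[C@H](C(C)=C)CC1.[Li+] | intermediate (not isolated)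
5 | (5R,6S)-6-[2-(methoxy(methyl)amino)-2-oxoethyl]-2-methyl-5-(prop-1-en-2-yl)cyclohex-1-en-1-yl trifluoromethanesulfonate | CC1=C(OS(=O)(=O)C(F)(F)F)[C@@H](CC(=O)N(C)OC)[C@H](C(C)=C)CC1 | intermediate
6 | B-alkyl-9-BBN adduct of 5 (boron on the former =CH2 carbon, new centre as in 7) | CC1=C(OS(=O)(=O)C(F)(F)F)[C@@H](CC(=O)N(C)OC)[C@H]([C@@H](C)CB2C3CCCC2CCC3)CC1 | intermediate (not isolated)
7 | (5S,6S)-5-[(2R)-1-hydroxypropan-2-yl]-6-[2-(methoxy(methyl)amino)-2-oxoethyl]-2-methylcyclohex-1-en-1-yl trifluoromethanesulfonate | CC1=C(OS(=O)(=O)C(F)(F)F)[C@@H](CC(=O)N(C)OC)[C@H]([C@@H](C)CO)CC1 | intermediate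
8 | (5R,6S)-6-[2-(methoxy(methyl)amino)-2-oxoethyl]-2-methyl-5-[(2R)-1-oxopropan-2-yl]cyclohex-1-en-1-yl trifluoromethanesulfonate | CC1=C(OS(=O)(=O)C(F)(F)F)[C@@H](CC(=O)N(C)OC)[C@H]([C@@H](C)C=O)CC1 | intermediate (not isolated)
9 | (5S,6S)-5-[(2S)-but-3-en-2-yl]-6-[2-(methoxy(methyl)amino)-2-oxoethyl]-2-methylcyclohex-1-en-1-yl trifluoromethanesulfonate | CC1=C(OS(=O)(=O)C(F)(F)F)[C@@H](CC(=O)N(C)OC)[C@H]([C@@H](C)C=C)CC1 | intermediate
10 | (E)-3-iodo-2-methylprop-2-en-1-ol | OC/C(C)=C/I | starting material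
11 | B-alkyl-9-BBN adduct of 9 (boron on the terminal carbon of the former vinyl group) | CC1=C(OS(=O)(=O)C(F)(F)F)[C@@H](CC(=O)N(C)OC)[C@H]([C@@H](C)CCB2C3CCCC2CCC3)CC1 | intermediate (not isolated)
12 | (5S,6S)-5-[(2S,5E)-7-hydroxy-6-methylhept-5-en-2-yl]-6-[2-(methoxy(methyl)amino)-2-oxoethyl]-2-methylcyclohex-1-en-1-yl trifluoromethanesulfonate | CC1=C(OS(=O)(=O)C(F)(F)F)[C@@H](CC(=O)N(C)OC)[C@H]([C@@H](C)CC/C=C(\C)CO)CC1 | intermediate
13 | 4-bromobut-1-yne | C#CCCBr | starting material
14 | 2-(2-bromoethyl)buta-1,3-diene | C=CC(=C)CCBr | intermediate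
15 | (3-methylidenepent-4-en-1-yl)zinc bromide | C=CC(=C)CC[Zn]Br | intermediate (not isolated)
16 | 2-[(1S,6S)-6-[(2S,5E)-7-hydroxy-6-methylhept-5-en-2-yl]-3-methyl-2-(3-methylidenepent-4-en-1-yl)cyclohex-2-en-1-yl]-N-methoxy-N-methylacetamide | CC1=C(CCC(=C)C=C)[C@@H](CC(=O)N(C)OC)[C@H]([C@@H](C)CC/C=C(\C)CO)CC1 | intermediate
17 | 1-[(1S,6S)-6-[(2S,5E)-7-hydroxy-6-methylhept-5-en-2-yl]-3-methyl-2-(3-methylidenepent-4-en-1-yl)cyclohex-2-en-1-yl]-3-(trimethylsilyl)propan-2-one | CC1=C(CCC(=C)C=C)[C@@H](CC(=O)C[Si](C)(C)C)[C@H]([C@@H](C)CC/C=C(\C)CO)CC1 | intermediate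
18 | triisopropyl{[(1Z)-1-[(1R,6S)-3-methyl-2-(3-methylidenepent-4-en-1-yl)-6-[(2S,5E)-6-methyl-7-(triisopropylsilyloxy)hept-5-en-2-yl]cyclohex-2-en-1-yl]-3-(trimethylsilyl)prop-1-en-2-yl]oxy}silane | CC1=C(CCC(=C)C=C)[C@@H](/C=C(\O[Si](C(C)C)(C(C)C)C(C)C)C[Si](C)(C)C)[C@H]([C@@H](C)CC/C=C(\C)CO[Si](C(C)C)(C(C)C)C(C)C)CC1 | intermediate
19 | 2-(triisopropylsilyloxy)allyl cation from 18 (charge shared by the ring-bound carbon and the terminal CH2) | CC1=C(CCC(=C)C=C)[C@@H]([CH+]C(=C)O[Si](C(C)C)(C(C)C)C(C)C)[C@H]([C@@H](C)CC/C=C(\C)CO[Si](C(C)C)(C(C)C)C(C)C)CC1 | intermediate (not isolated)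
20 | (1S,2R,3S)-6-methyl-3-[(2S,5E)-6-methyl-7-(triisopropylsilyloxy)hept-5-en-2-yl]tricyclo[8.4.1.0^2,7]pentadeca-6,10-dien-14-one | O=C1CCC=C2CCC3=C(C)CC[C@@H]([C@@H](C)CC/C=C(\C)CO[Si](C(C)C)(C(C)C)C(C)C)[C@@H]3[C@@H]1C2 | intermediate
21 | triisopropylsilyl ether of 22 | C=C1CCC=C2CCC3=C(C)CC[C@@H]([C@@H](C)CC/C=C(\C)CO[Si](C(C)C)(C(C)C)C(C)C)[C@@H]3[C@@H]1C2 | intermediate (not isolated)
22 | (2E,6S)-2-methyl-6-[(1S,2R,3S)-6-methyl-14-methylidenetricyclo[8.4.1.0^2,7]pentadeca-6,10-dien-3-yl]hept-2-en-1-ol | C=C1CCC=C2CCC3=C(C)CC[C@@H]([C@@H](C)CC/C=C(\C)CO)[C@@H]3[C@@H]1C2 | target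

## Step count and risks

Total steps: 11 (ten from carvone plus the preparation of 14). Longest linear sequence: 10 steps (1 → 22).

Steps most likely to fail:

Step 10 (the proposed anodic cycloaddition). Possible failures are loss of the oxygen-bound silyl group from the radical cation instead of the carbon-bound one, proton loss from cation 19 to a silyloxydiene, or five-ring closure. The fallback uses known oxyallyl chemistry and sets out from 16. Chloromethyllithium (ICH2Cl, MeLi·LiBr, THF, −78 °C) converts the Weinreb amide into the α-chloromethyl ketone F1. Sodium trifluoroethoxide in trifluoroethanol (base-induced ionisation of an α-chloroketone to the oxyallyl cation) then gives, by the same tethered (4+3) closure, the hydroxy ketone F2. Excess Ph3P=CH2 converts F2 directly into 22, where the fallback rejoins the route.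

Step 3 (configuration of the CH–CH3 centre). The selectivity could be low or reversed on this substrate. The fallback sets out from 5. Allylic oxidation of the isopropenyl methyl group (SeO2, t-BuOOH, then Dess–Martin periodinane) gives the 2-substituted acrolein F3. Diimide reduction of its 1,1-disubstituted double bond (2-nitrobenzenesulfonylhydrazide, Et3N), the substrate-controlled reduction used to turn artemisinic acid into dihydroartemisinic acid, gives aldehyde 8. The fallback rejoins the route at 8, which is taken straight into the Wittig half of step 4.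

Step 5 (alkylborane and enol triflate in one molecule). If palladium inserts into the triflate, the borane closes a six-membered ring instead of coupling with 10. The fallback sets out from 9 and changes the order of bond formation. Negishi coupling of 9 with 15 (Pd(OAc)2, SPhos) first gives the diene amide F4. Then 9-BBN (1.05 equiv, 0 °C), which reacts with the monosubstituted alkene well ahead of the conjugated diene, and coupling with 10 under the conditions of step 5 give 16, where the fallback rejoins the route.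

## Further compounds

F1 | step 10 | 1-chloro-3-[(1S,6S)-6-[(2S,5E)-7-hydroxy-6-methylhept-5-en-2-yl]-3-methyl-2-(3-methylidenepent-4-en-1-yl)cyclohex-2-en-1-yl]propan-2-one | CC1=C(CCC(=C)C=C)[C@@H](CC(=O)CCl)[C@H]([C@@H](C)CC/C=C(\C)CO)CC1
F2 | step 10 | (1S,2R,3S)-3-[(2S,5E)-7-hydroxy-6-methylhept-5-en-2-yl]-6-methyltricyclo[8.4.1.0^2,7]pentadeca-6,10-dien-14-one | O=C1CCC=C2CCC3=C(C)CC[C@@H]([C@@H](C)CC/C=C(\C)CO)[C@@H]3[C@@H]1C2
F3 | step 3 | (5R,6S)-6-[2-(methoxy(methyl)amino)-2-oxoethyl]-2-methyl-5-(3-oxoprop-1-en-2-yl)cyclohex-1-en-1-yl trifluoromethanesulfonate | CC1=C(OS(=O)(=O)C(F)(F)F)[C@@H](CC(=O)N(C)OC)[C@H](C(=C)C=O)CC1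
F4 | step 5 | 2-[(1S,6S)-6-[(2S)-but-3-en-2-yl]-3-methyl-2-(3-methylidenepent-4-en-1-yl)cyclohex-2-en-1-yl]-N-methoxy-N-methylacetamide | CC1=C(CCC(=C)C=C)[C@@H](CC(=O)N(C)OC)[C@H]([C@@H](C)C=C)CC1
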